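Remark: the target is taken as the open para-quinone methide written in its SMILES. It has no stereocentre and, because the dienone ring is symmetrical, no geometric isomer at the Cm=C bond.

## Structural features

Selaginellin F is built on a benzene ring A with four contiguous substituents: ring B (2,4-dihydroxyphenyl) on C2, the diarylmethylene carbon Cm on C1, a (4-hydroxyphenyl)ethynyl group on C6 and CH2OH on C5; C3 and C4 carry hydrogen. Cm is the exocyclic carbon of a para-quinone methide: it is doubly bonded to C-4 of a cyclohexa-2,5-dienone and singly bonded to a 4-hydroxyphenyl ring, so the two rings on Cm are the two tautomeric halves of one bis(4-hydroxyphenyl)methylene unit. The target has no stereocentres at all; the only stereocentres on the way are the two epoxide carbons of 20, which are cis by necessity and disappear in step 12. The fragile parts are the quinone methide (electrophilic at Cm, with the 2'-hydroxyl of ring B within reach), the electron-rich diarylalkyne, the benzylic alcohol and the phenols, which argues for unmasking everything in the last step. The real difficulty is the 1,2,3,4-tetrasubstituted ring A, in which the two bulkiest groups (Cm and ring B) are neighbours and Cm is also ortho to the alkyne. The key step uses the fact that Cm on C1 and the alkyne on C6 are ortho and end in the same 4-oxygenated phenyl group. A bond between Cm and the distal alkyne carbon would give a 2,3-diarylindenone (Cm = indenone C-3, the alkyne carbons = C-1 and C-2). Both groups can therefore come from one symmetrical diarylacetylene that is annulated onto an ortho-bromobenzaldehyde and later re-opened between C-2 and C-3.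

## Logic of the disconnections

26 back to 24. No skeletal bond is cut. The Cm=C bond and the six free hydroxyl groups are traced to a tertiary triarylcarbinol carrying six MOM acetals. This keeps the quinone methide and the phenols masked until the end with a single kind of protecting group. The forward step must cleave six acetals and ionise the carbinol (through 25) with acid mild enough to spare the alkyne.

24 back to 22 and 23. The bond from Cm to one of its two identical aryl rings is cut. Either cut gives the same ketone, and the nucleophile 23 comes from 14, which the route already contains. The forward step is an addition to a diaryl ketone with two ortho neighbours; the ketone cannot enolise, so only steric hindrance has to be overcome.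

22 back to 20 (through 21) and then to 19. The ketone carbon on C1 is reconnected to the distal alkyne carbon, which is the indenone C-2–C-3 bond, and the epoxide is traced to the enone. The ortho ketone/alkyne pair becomes one five-membered ring that an annulation can make, so neither group has to be introduced separately at a crowded position. The forward steps are a nucleophilic epoxidation of a tetrasubstituted enone and a fragmentation in which only the epoxide-bearing bond can break; this fixes which carbon becomes ketone and which alkyne.

19 back to 12 and 18. The bonds C1–Cm (indenone C-3–C-3a) and C-1–C-2 are cut. This gives a bromoaldehyde and a symmetrical alkyne, so the annulation has no regiochemical question. The halogen must sit on C1 and the formyl group on C6 (the reverse would exchange ketone and alkyne), and palladium must insert into a bromide with two ortho neighbours.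

12 back to 10 (through 11), 9 and 8. The C6–CHO bond is cut to a C6–I bond, the benzylic MOM ether is traced to the alcohol and this to the ester. A deprotonation of the analogue of 10 with hydrogen on C6 would have to compete with the position between the two acetal oxygens of ring B and with the benzylic CH2. An iodine on C6 makes the metalation site unambiguous through halogen–magnesium exchange. The forward exchange must take iodine and leave bromine, and the arylmagnesium ortho to bromine must not eliminate to an aryne.

8 back to 6 (through 7). The C6–I bond is cut. In 6 the C6 hydrogen is the only one flanked by both the ester and the bromine, so it is the most acidic and best coordinated position. The ester thus serves twice, first as directing group and then as the source of the C5 CH2OH. The forward step needs a hindered magnesium amide that neither adds to the ester nor exchanges halogen.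

6 back to 5 and 4. The biaryl bond C2–C-1' is cut. In 5 iodine and bromine are already differentiated, so ring B can be attached at C2 while the C1 bromide is kept. The forward coupling must be selective for iodide.

4 back to 2 (through 3) and 1. The C–B bond and the two O–acetal bonds are cut, which leads to a commercial bromoresorcinol. The forward exchange must be faster than ortho-deprotonation between the acetal oxygens.

18 back to 14 and 15 (through 16 and 17), and 14 back to 13. Both aryl–alkyne bonds are cut. The alkyne is symmetrical, so one aryl iodide is used twice and no cross-selectivity is needed. The forward step combines two Sonogashira couplings and a desilylation in one flask.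

## Other disconnections considered

Alternative 1: Ring A is cut at C1–C2, C3–C4 and C5–C6 back to the acyclic triyne A2. In A2 an aryl ester joins the ring B alkyne to a silylpropiolate, and a diisopropylsilyl ether joins that to propargyl alcohol. In the forward sense RhCl(PPh3)3, a monovalent rhodium complex, would cyclotrimerise A2 to A1, closing ring A, the six-membered lactone and the five-membered oxasilole at once.
- In its favour: the two tethers fix every position of ring A, so the tetrasubstituted arene and the biaryl bond arise together from simple alkynes. The 2'-oxygen of ring B is set apart from the 4'-oxygen. The lactone carbonyl on C1 is at the right oxidation level to take both rings of Cm from two equivalents of 23.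
- Against it here: an aryl ester prefers the conformation that holds its two alkynes apart, so closure through the ester tether is the weak point. A2 combines an aryl propiolate, an alkynyl–silicon bond and a silyl ether, all sensitive to bases and nucleophiles. After A1 the C6–Si bond still has to become the C6–alkyne bond (ipso-halogenation, then Sonogashira coupling at a carbon flanked by the lactone carbonyl and CH2O) before the lactone is opened.
- Comparison: for ring A itself it is the better plan, since the ring is made fully substituted in one step where the chosen plan needs steps 3 to 7. In regiocontrol the two are equal, because the symmetry of 18 and the tethers of A2 both remove the question. In mechanism the chosen annulation has the closer precedent for its substrate class, while the ester-tethered trimerisation carries a conformational penalty. In step economy the two are about equal, because what A1 saves on ring A is spent on the silicon-to-alkyne exchange and on making A2.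

Alternative 2: Ring A is cut at C1–C2 and C3–C4, with CO2 restored across C1 and C4, to the 2-pyrone A4 and the ring B alkyne A5. On heating, an inverse-demand Diels–Alder addition (terminal alkyne carbon to pyrone C-6, aryl-bearing carbon to pyrone C-3) followed by retro-Diels–Alder loss of CO2 would give the benzoate A3.
- In its favour: A3 already holds the ketone on C1 and the alkyne on C6; it is the ester analogue of 22. The epoxidation and fragmentation of the chosen plan (steps 11 and 12) are therefore not needed, and on this point the alternative is the better. Ring B is joined without a cross-coupling and without a metal. The polarity match (electron-rich arylalkyne, doubly acceptor-substituted pyrone) points in the right direction.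
- Against it here: A4 is a densely functionalised, base-sensitive heterocycle with four different substituents and needs a multi-step synthesis with its own regiochemical questions. Its internal alkyne is a second possible 2π partner. The regiochemistry rests on electronic bias alone, and the required orientation places ring B next to the aroyl group, the more crowded outcome. C5 arrives as a methyl ester next to a diaryl ketone, so the aryllithium addition of step 13 would have to distinguish the two or be preceded by redox adjustments.
- Comparison: the two plans are equal in convergence (three fragments each). The alternative is mechanistically simpler (thermal, no catalyst) but less certain in regiochemistry. It is probably no shorter once A4 and the ester problem are counted.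

Alternative 3: The biaryl bond C2–C-1' is cut in the lactone A6, back to the aryl ester A7. In the forward sense Pd(OAc)2 and PCy3 with K2CO3 and pivalic acid would be used: zerovalent palladium inserts into the C2–I bond, and a carboxylate-assisted metalation–deprotonation at the phenol-ring position para to OMOM closes the six-membered lactone.
- In its favour: the lactone carbonyl is Cm at the acid oxidation level, so two equivalents of 23 would install both Cm rings in one step and free the 2'-hydroxyl at the same time. The C6 bromide remains for a Sonogashira coupling with 17 (isolated for this purpose). No redox detour is needed, and the sequence after A6 is about three steps, so this is the better plan in step economy.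
- Against it here: the acid part of A7 is again a 1,2,3,4-tetrasubstituted benzene (Br, I, carboxyl, CH2O), no easier to make than 12, and it must be esterified at a carboxyl flanked by two halogens. The arylation must choose iodine over bromine and the less hindered of the two positions ortho to the ester oxygen. The Sonogashira coupling must then occur at a bromide flanked by the lactone carbonyl and CH2OTBS. The 2'-hydroxyl is unmasked early, next to the future cationic Cm, and two kinds of protecting group are carried.
- Comparison: in structure both plans face the same ring A problem. In mechanism both key steps are palladium-catalysed C–C bond formations at a crowded carbon; the chosen one has no site-selectivity issue, the alternative has two (halide and C–H site). In step economy the alternative is the shorter.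

Key step: step 10

## Route

Step 1
Reactants: 1 4-bromoresorcinol
Product: 2 1-bromo-2,4-bis(methoxymethoxy)benzene
Conditions: MOMCl (2.6 equiv), i-Pr2NEt (3 equiv), CH2Cl2, 0 °C → rt
Reagents that add atoms: chloromethyl methyl ether, COCCl
Why: O-Alkylation of both phenols (Williamson-type acetal formation); the MOM acetals withstand every basic and organometallic step that follows and are removed together in the last step.

Step 2
Reactants: 2 1-bromo-2,4-bis(methoxymethoxy)benzene
Product: 4 2-[2,4-bis(methoxymethoxy)phenyl]-4,4,5,5-tetramethyl-1,3,2-dioxaborolane, via aryllithium 3 (not isolated)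
Conditions: n-BuLi (1.05 equiv), THF, −78 °C; i-PrOBpin (1.3 equiv), −78 °C → rt; aq. NH4Cl
Reagents that add atoms: 2-isopropoxy-4,4,5,5-tetramethyl-1,3,2-dioxaborolane, CC(C)OB1OC(C)(C)C(C)(C)O1
Why: Bromine–lithium exchange at −78 °C is far faster than deprotonation between the two acetal oxygens, and 3 is trapped at once by the borate ester. The pinacol boronate can be purified without acid, which spares the MOM groups.

Step 3
Reactants: 5 methyl 3-bromo-4-iodobenzoate; 4 2-[2,4-bis(methoxymethoxy)phenyl]-4,4,5,5-tetramethyl-1,3,2-dioxaborolane
Product: 6 methyl 3-bromo-4-[2,4-bis(methoxymethoxy)phenyl]benzoate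
Conditions: Pd(PPh3)4 (5 mol%), Na2CO3 (aq.), DME, 70 °C
Reagents that add atoms: none
Why: Suzuki–Miyaura coupling; zerovalent palladium inserts into C–I much faster than into the neighbouring C–Br, so the C2–C-1' bond is formed and the bromide is kept for the key step.

Step 4
Reactants: 6 methyl 3-bromo-4-[2,4-bis(methoxymethoxy)phenyl]benzoate
Product: 8 methyl 3-bromo-2-iodo-4-[2,4-bis(methoxymethoxy)phenyl]benzoate, via arylmagnesium chloride 7 (not isolated)
Conditions: TMPMgCl·LiCl (1.2 equiv), THF, −20 → 0 °C; I2 (1.3 equiv), −20 °C → rt; aq. Na2S2O3
Reagents that add atoms: iodine, II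
Why: Directed ortho-magnesiation of a 3-halobenzoate: the hindered amide base removes the one hydrogen flanked by the coordinating ester and the acidifying bromine, without adding to the ester or exchanging halogen, and 7 is stable at 0 °C. The hydrogen between the acetal oxygens of ring B is not acidic enough for this base, and the iodine quench marks C6 for the later formylation.

Step 5
Reactants: 8 methyl 3-bromo-2-iodo-4-[2,4-bis(methoxymethoxy)phenyl]benzoate
Product: 9 {3-bromo-2-iodo-4-[2,4-bis(methoxymethoxy)phenyl]phenyl}methanol
Conditions: DIBAL-H (2.5 equiv), CH2Cl2, −78 → 0 °C; aq. potassium sodium tartrate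
Reagents that add atoms: none
Why: Reduction of the ester to the primary alcohol with an aluminium hydride that leaves aryl iodide, aryl bromide and acetals untouched at low temperature.

Step 6
Reactants: 9 {3-bromo-2-iodo-4-[2,4-bis(methoxymethoxy)phenyl]phenyl}methanol
Product: 10 2-bromo-3-iodo-1-[2,4-bis(methoxymethoxy)phenyl]-4-[(methoxymethoxy)methyl]benzene
Conditions: MOMCl (1.5 equiv), i-Pr2NEt (2 equiv), CH2Cl2, 0 °C → rt
Reagents that add atoms: chloromethyl methyl ether, COCCl
Why: MOM ether formation on the primary benzylic alcohol; using the same acetal as on the phenols allows a single deprotection at the end.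

Step 7
Reactants: 10 2-bromo-3-iodo-1-[2,4-bis(methoxymethoxy)phenyl]-4-[(methoxymethoxy)methyl]benzene
Product: 12 2-bromo-3-[2,4-bis(methoxymethoxy)phenyl]-6-[(methoxymethoxy)methyl]benzaldehyde, via arylmagnesium chloride 11 (not isolated)
Conditions: i-PrMgCl·LiCl (1.15 equiv), THF, −40 °C; DMF (3 equiv), −40 °C → rt; aq. NH4Cl
Reagents that add atoms: N,N-dimethylformamide, CN(C)C=O
Why: Iodine–magnesium exchange takes C–I and not C–Br at −40 °C, helped by the ortho bromine and the chelating CH2OMOM group, and 11 does not eliminate to an aryne at this temperature. Formylation with DMF (Bouveault-type) then places CHO on C6 with no competition from ring B.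

Step 8
Reactants: 13 4-iodophenol
Product: 14 1-iodo-4-(methoxymethoxy)benzene
Conditions: MOMCl (1.3 equiv), i-Pr2NEt (1.5 equiv), CH2Cl2, 0 °C → rt
Reagents that add atoms: chloromethyl methyl ether, COCCl
Why: O-Alkylation of the phenol to the MOM acetal; 14 serves twice, for the alkyne 18 and for the aryllithium 23.

Step 9
Reactants: 14 1-iodo-4-(methoxymethoxy)benzene; 15 trimethylsilylacetylene
Product: 18 1,2-bis[4-(methoxymethoxy)phenyl]ethyne, via silylalkyne 16 (not isolated), via terminal alkyne 17 (not isolated)
Conditions: 14 (2 equiv), 15 (1 equiv), PdCl2(PPh3)2 (3 mol%), CuI (5 mol%), DBU (6 equiv), H2O (0.5 equiv), MeCN, rt → 60 °C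
Reagents that add atoms: none
Why: One-pot double Sonogashira coupling: the first coupling gives 16, DBU and water remove the silyl group to give 17, and 17 couples with the second equivalent of 14. The product is symmetrical, so no cross-selectivity is required.

Step 10
Reactants: 12 2-bromo-3-[2,4-bis(methoxymethoxy)phenyl]-6-[(methoxymethoxy)methyl]benzaldehyde; 18 1,2-bis[4-(methoxymethoxy)phenyl]ethyne
Product: 19 4-[2,4-bis(methoxymethoxy)phenyl]-7-[(methoxymethoxy)methyl]-2,3-bis[4-(methoxymethoxy)phenyl]-1H-inden-1-one
Conditions: Pd(OAc)2 (10 mol%), NaOAc (4 equiv), n-Bu4NCl (1 equiv), 18 (1.5 equiv), DMF, 100 °C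
Reagents that add atoms: none
Why: Larock indenone annulation. Pd(OAc)2 is reduced in the flask to chloride-stabilised zerovalent palladium, which inserts into the C1–Br bond of 12. syn-Carbopalladation of 18 forms the C1–Cm bond (indenone C-3–C-3a) and leaves an alkenyl divalent palladium species next to the formyl group. Its addition to the carbonyl carbon, a 5-exo-trig closure, forms the C-1–C-2 bond and the five-membered ring; β-hydride elimination from the palladium alkoxide gives the ketone, and NaOAc takes up HBr to return zerovalent palladium. The closest known reaction type is the palladium-catalysed annulation of ortho-bromo- and ortho-iodobenzaldehydes with diarylacetylenes to 2,3-diarylindenones. No stereocentre is formed. Regioselectivity is not needed because 18 is symmetrical, and chemoselectivity is secured because 12 has a single carbon–halogen bond and carries only base-stable MOM acetals. The one real demand is insertion at a bromide with two ortho neighbours, for which ligand-free chloride conditions at 100 °C and an excess of 18 are chosen.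

Step 11
Reactants: 19 4-[2,4-bis(methoxymethoxy)phenyl]-7-[(methoxymethoxy)methyl]-2,3-bis[4-(methoxymethoxy)phenyl]-1H-inden-1-one
Product: 20 rac-4-[2,4-bis(methoxymethoxy)phenyl]-7-[(methoxymethoxy)methyl]-2,3-bis[4-(methoxymethoxy)phenyl]-2,3-epoxy-2,3-dihydro-1H-inden-1-one (cis-fused epoxide)
Conditions: 30% aq. H2O2, NaOH (0.5 equiv), MeOH–THF, 0 °C → rt, dark
Reagents that add atoms: hydrogen peroxide, OO
Why: Weitz–Scheffer nucleophilic epoxidation: hydroperoxide adds to the electron-poor C-3 and the enolate closes onto oxygen, a known way to 2,3-diarylindenone oxides. The two new stereocentres can only be cis because of the ring fusion, and the product is racemic. The work is done cold and in the dark because such oxides open to benzopyrylium oxides on heating or irradiation.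

Step 12
Reactants: 20 rac-4-[2,4-bis(methoxymethoxy)phenyl]-7-[(methoxymethoxy)methyl]-2,3-bis[4-(methoxymethoxy)phenyl]-2,3-epoxy-2,3-dihydro-1H-inden-1-one
Product: 22 {2',4'-bis(methoxymethoxy)-4-[(methoxymethoxy)methyl]-3-{[4-(methoxymethoxy)phenyl]ethynyl}biphenyl-2-yl}[4-(methoxymethoxy)phenyl]methanone, via tosylhydrazone 21 (not isolated)
Conditions: TsNHNH2 (1.3 equiv), CH2Cl2–AcOH (2:1), −20 °C → rt
Reagents that add atoms: none
Why: Eschenmoser–Tanabe fragmentation: 21 opens the epoxide to an azoalkene alkoxide in which the ring holds the C-2–C-3 bond anti to the C-1–N bond. Loss of sulfinate and N2 cleaves C-2–C-3, so C-3 becomes the C1 aryl ketone and C-1/C-2 become the C6 alkyne. Only the epoxide-bearing bond can break, and the alkyne formed is acyclic, so no ring strain opposes it.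

Step 13
Reactants: 22 {2',4'-bis(methoxymethoxy)-4-[(methoxymethoxy)methyl]-3-{[4-(methoxymethoxy)phenyl]ethynyl}biphenyl-2-yl}[4-(methoxymethoxy)phenyl]methanone; 14 1-iodo-4-(methoxymethoxy)benzene
Product: 24 {2',4'-bis(methoxymethoxy)-4-[(methoxymethoxy)methyl]-3-{[4-(methoxymethoxy)phenyl]ethynyl}biphenyl-2-yl}bis[4-(methoxymethoxy)phenyl]methanol, via aryllithium 23 (not isolated)
Conditions: 14 (3 equiv), t-BuLi (6 equiv), Et2O, −78 °C; then 22, THF, −78 → 0 °C; aq. NH4Cl
Reagents that add atoms: none
Why: Iodine–lithium exchange on 14, then 1,2-addition of 23 to the non-enolisable diaryl ketone; excess reagent and warming to 0 °C answer the two ortho substituents. The carbinol carbon bears two identical aryl groups and is not a stereocentre.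

Step 14
Reactants: 24 {2',4'-bis(methoxymethoxy)-4-[(methoxymethoxy)methyl]-3-{[4-(methoxymethoxy)phenyl]ethynyl}biphenyl-2-yl}bis[4-(methoxymethoxy)phenyl]methanol
Product: 26 Selaginellin F, via deprotected carbinol 25 (not isolated)
Conditions: 3 M aq. HCl, MeOH–THF, 45 °C; NaHCO3 to pH 6–7
Reagents that add atoms: none
Why: Acid cleavage of the six MOM acetals and acid-promoted ionisation of the triarylcarbinol give a diarylmethyl cation stabilised by two para oxygens. On neutralisation it loses a phenolic proton to give the para-quinone methide (fuchsone formation); no stereocentre is involved.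

## Compound list

1 | 4-bromoresorcinol (4-bromobenzene-1,3-diol) | Oc1ccc(Br)c(O)c1 | starting material
2 | 1-bromo-2,4-bis(methoxymethoxy)benzene | COCOc1ccc(Br)c(OCOC)c1 | intermediate
3 | [2,4-bis(methoxymethoxy)phenyl]lithium (formed in the flask) | [Li]c1ccc(OCOC)cc1OCOC | intermediate
4 | 2-[2,4-bis(methoxymethoxy)phenyl]-4,4,5,5-tetramethyl-1,3,2-dioxaborolane | COCOc1ccc(B2OC(C)(C)C(C)(C)O2)c(OCOC)c1 | intermediate
5 | methyl 3-bromo-4-iodobenzoate | COC(=O)c1ccc(I)c(Br)c1 | starting material
6 | methyl 3-bromo-4-[2,4-bis(methoxymethoxy)phenyl]benzoate | COC(=O)c1ccc(-c2ccc(OCOC)cc2OCOC)c(Br)c1 | intermediate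
7 | chloro{2-bromo-3-[2,4-bis(methoxymethoxy)phenyl]-6-(methoxycarbonyl)phenyl}magnesium–lithium chloride (formed in the flask) | COC(=O)c1ccc(-c2ccc(OCOC)cc2OCOC)c(Br)c1[Mg]Cl.[Li+].[Cl-] | intermediate
8 | methyl 3-bromo-2-iodo-4-[2,4-bis(methoxymethoxy)phenyl]benzoate | COC(=O)c1ccc(-c2ccc(OCOC)cc2OCOC)c(Br)c1I | intermediate
9 | {3-bromo-2-iodo-4-[2,4-bis(methoxymethoxy)phenyl]phenyl}methanol | OCc1ccc(-c2ccc(OCOC)cc2OCOC)c(Br)c1I | intermediate
10 | 2-bromo-3-iodo-1-[2,4-bis(methoxymethoxy)phenyl]-4-[(methoxymethoxy)methyl]benzene | COCOCc1ccc(-c2ccc(OCOC)cc2OCOC)c(Br)c1I | intermediate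
11 | chloro{2-bromo-3-[2,4-bis(methoxymethoxy)phenyl]-6-[(methoxymethoxy)methyl]phenyl}magnesium–lithium chloride (formed in the flask) | COCOCc1ccc(-c2ccc(OCOC)cc2OCOC)c(Br)c1[Mg]Cl.[Li+].[Cl-] | intermediate
12 | 2-bromo-3-[2,4-bis(methoxymethoxy)phenyl]-6-[(methoxymethoxy)methyl]benzaldehyde | COCOCc1ccc(-c2ccc(OCOC)cc2OCOC)c(Br)c1C=O | intermediate
13 | 4-iodophenol | Oc1ccc(I)cc1 | starting material
14 | 1-iodo-4-(methoxymethoxy)benzene | COCOc1ccc(I)cc1 | intermediate
15 | trimethylsilylacetylene (ethynyltrimethylsilane) | C#C[Si](C)(C)C | starting material
16 | {[4-(methoxymethoxy)phenyl]ethynyl}trimethylsilane (formed in the flask) | COCOc1ccc(C#C[Si](C)(C)C)cc1 | intermediate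
17 | 1-ethynyl-4-(methoxymethoxy)benzene (formed in the flask) | COCOc1ccc(C#C)cc1 | intermediate
18 | 1,2-bis[4-(methoxymethoxy)phenyl]ethyne | COCOc1ccc(C#Cc2ccc(OCOC)cc2)cc1 | intermediate
19 | 4-[2,4-bis(methoxymethoxy)phenyl]-7-[(methoxymethoxy)methyl]-2,3-bis[4-(methoxymethoxy)phenyl]-1H-inden-1-one | COCOCc1ccc(-c2ccc(OCOC)cc2OCOC)c2c1C(=O)C(c1ccc(OCOC)cc1)=C2c1ccc(OCOC)cc1 | intermediate
20 | rac-4-[2,4-bis(methoxymethoxy)phenyl]-7-[(methoxymethoxy)methyl]-2,3-bis[4-(methoxymethoxy)phenyl]-2,3-epoxy-2,3-dihydro-1H-inden-1-one (cis-fused epoxide; racemic, one enantiomer written) | O=C1c2c(COCOC)ccc(-c3ccc(OCOC)cc3OCOC)c2[C@]3(c4ccc(OCOC)cc4)O[C@]13c5ccc(OCOC)cc5 | intermediate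
21 | C-1 tosylhydrazone of 20 (racemic, one enantiomer written; C=N geometry not defined; formed in the flask) | Cc1ccc(cc1)S(=O)(=O)NN=C1c2c(COCOC)ccc(-c3ccc(OCOC)cc3OCOC)c2[C@]3(c4ccc(OCOC)cc4)O[C@]13c5ccc(OCOC)cc5 | intermediate
22 | {2',4'-bis(methoxymethoxy)-4-[(methoxymethoxy)methyl]-3-{[4-(methoxymethoxy)phenyl]ethynyl}biphenyl-2-yl}[4-(methoxymethoxy)phenyl]methanone | COCOCc1ccc(-c2ccc(OCOC)cc2OCOC)c(C(=O)c2ccc(OCOC)cc2)c1C#Cc1ccc(OCOC)cc1 | intermediate
23 | [4-(methoxymethoxy)phenyl]lithium (formed in the flask) | [Li]c1ccc(OCOC)cc1 | intermediate
24 | {2',4'-bis(methoxymethoxy)-4-[(methoxymethoxy)methyl]-3-{[4-(methoxymethoxy)phenyl]ethynyl}biphenyl-2-yl}bis[4-(methoxymethoxy)phenyl]methanol | COCOCc1ccc(-c2ccc(OCOC)cc2OCOC)c(C(O)(c2ccc(OCOC)cc2)c2ccc(OCOC)cc2)c1C#Cc1ccc(OCOC)cc1 | intermediate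
25 | {2',4'-dihydroxy-4-(hydroxymethyl)-3-[(4-hydroxyphenyl)ethynyl]biphenyl-2-yl}bis(4-hydroxyphenyl)methanol (formed in the flask) | OCc1ccc(-c2ccc(O)cc2O)c(C(O)(c2ccc(O)cc2)c2ccc(O)cc2)c1C#Cc1ccc(O)cc1 | intermediate
26 | Selaginellin F, 4-{[2',4'-dihydroxy-4-(hydroxymethyl)-3-[(4-hydroxyphenyl)ethynyl]biphenyl-2-yl](4-hydroxyphenyl)methylidene}cyclohexa-2,5-dien-1-one | O=C1C=CC(=C(c2ccc(O)cc2)c2c(-c3ccc(O)cc3O)ccc(CO)c2C#Cc2ccc(O)cc2)C=C1 | target

## Step count and least certain steps

Total step count: 14. Longest linear sequence: 12 steps (1 → 2 → 4 → 6 → 8 → 9 → 10 → 12 → 19 → 20 → 22 → 24 → 26; steps 1 to 7 and 10 to 14).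

Step 10 (key step). The most likely failure is slow oxidative addition and alkyne insertion at a bromide flanked by the formyl group and ring B. Hydrodebromination, decarbonylation of the aldehyde or oligomerisation of 18 could then overtake the annulation. The fallback sets out from 12 and 18. A nickel-catalysed reductive carbocyclisation (NiBr2(dppe), Zn, MeCN, 80 °C), a known route from ortho-halobenzaldehydes and alkynes to indenols, would be used; zerovalent nickel inserts more readily into hindered aryl bromides and the alkenylnickel adds to the aldehyde. It should give the indenol F1. Oxidation of this benzylic, allylic alcohol with MnO2 comes back to the route at 19.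

Step 12. The likely failure is acid-induced opening of the epoxide at C-3, which is benzylic and carries a para-alkoxyphenyl group, before the hindered C-1 ketone has formed its hydrazone. Skeletal rearrangement or valence isomerisation would then replace fragmentation. The fallback sets out from 12 and builds the alkyne and the carbinol conventionally:
- Seyferth–Gilbert homologation (dimethyl (1-diazo-2-oxopropyl)phosphonate, K2CO3, MeOH) gives the terminal alkyne F2.
- Sonogashira coupling with 14 (PdCl2(PPh3)2, CuI, Et3N, rt) gives the bromo diarylalkyne F3; the iodide of 14 reacts and the hindered bromide of F2 does not.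
- Bromine–lithium exchange (t-BuLi, THF, −78 °C) gives the aryllithium F4, which is added to the diaryl ketone F5 (made from 4,4'-dihydroxybenzophenone and MOMCl).

This comes back to the route at 24 and bypasses steps 10 to 13.

Step 11. The likely failure is slow conjugate addition of hydroperoxide at the crowded C-3, which carries an electron-rich aryl group and sits next to ring B. Attack at the C-1 carbonyl with ring cleavage could then compete. The fallback sets out from 19. Luche reduction (NaBH4, CeCl3·7H2O, MeOH) gives the indenol F1, whose electron-rich tetrasubstituted alkene is epoxidised electrophilically with dimethyldioxirane in acetone to the epoxy alcohol F6. Either C-1 epimer serves, because Dess–Martin oxidation (NaHCO3 buffer) removes that centre and comes back to the route at 20.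

Step 4. The likely failures are incomplete or misdirected magnesiation (at the hydrogen ortho to the ester only) and attack of 7 on the methyl ester of a second molecule. The fallback sets out from 6. Saponification (LiOH, THF–H2O) gives the acid F7. Carboxylate-directed ortho-lithiation with LiTMP (2.2 equiv, THF, −50 °C), a known reaction of 3-bromobenzoic acids, gives the dianion F8, and an iodine quench gives the iodo acid F9. Reduction with BH3·THF comes back to the route at 9.

Step 14. The likely failure is loss of chemoselectivity during global deprotection. Acid strong enough for six acetals may hydrate the electron-rich alkyne or let the C5 hydroxymethyl or the 2'-hydroxyl add to the alkyne or to cationic Cm (six-membered ether closure). The fallback sets out from 24. The acetals are cleaved without protic acid using TMSOTf and 2,2'-bipyridyl (CH2Cl2, 0 °C) followed by water, and 25 is isolated. Dehydration with a trace of AcOH then comes back to the route at 26; no new compound is needed.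

## Further compounds

F1 | step 10 | 4-[2,4-bis(methoxymethoxy)phenyl]-7-[(methoxymethoxy)methyl]-2,3-bis[4-(methoxymethoxy)phenyl]-1H-inden-1-ol (racemic, one enantiomer written) | O[C@@H]1c2c(COCOC)ccc(-c3ccc(OCOC)cc3OCOC)c2C(c4ccc(OCOC)cc4)=C1c5ccc(OCOC)cc5
F2 | step 12 | 2-bromo-3-ethynyl-1-[2,4-bis(methoxymethoxy)phenyl]-4-[(methoxymethoxy)methyl]benzene | COCOCc1ccc(-c2ccc(OCOC)cc2OCOC)c(Br)c1C#C
F3 | step 12 | 2-bromo-1-[2,4-bis(methoxymethoxy)phenyl]-4-[(methoxymethoxy)methyl]-3-{[4-(methoxymethoxy)phenyl]ethynyl}benzene | COCOCc1ccc(-c2ccc(OCOC)cc2OCOC)c(Br)c1C#Cc1ccc(OCOC)cc1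
F4 | step 12 | {2',4'-bis(methoxymethoxy)-4-[(methoxymethoxy)methyl]-3-{[4-(methoxymethoxy)phenyl]ethynyl}biphenyl-2-yl}lithium | COCOCc1ccc(-c2ccc(OCOC)cc2OCOC)c([Li])c1C#Cc1ccc(OCOC)cc1
F5 | step 12 | bis[4-(methoxymethoxy)phenyl]methanone | COCOc1ccc(cc1)C(=O)c1ccc(OCOC)cc1
F6 | step 11 | rac-4-[2,4-bis(methoxymethoxy)phenyl]-7-[(methoxymethoxy)methyl]-2,3-bis[4-(methoxymethoxy)phenyl]-2,3-epoxy-2,3-dihydro-1H-inden-1-ol (cis-fused epoxide; hydroxyl syn to the epoxide oxygen written; racemic) | O[C@@H]1c2c(COCOC)ccc(-c3ccc(OCOC)cc3OCOC)c2[C@]3(c4ccc(OCOC)cc4)O[C@]13c5ccc(OCOC)cc5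
F7 | step 4 | 3-bromo-4-[2,4-bis(methoxymethoxy)phenyl]benzoic acid | OC(=O)c1ccc(-c2ccc(OCOC)cc2OCOC)c(Br)c1
F8 | step 4 | lithium 3-bromo-2-lithio-4-[2,4-bis(methoxymethoxy)phenyl]benzoate | [Li+].[O-]C(=O)c1ccc(-c2ccc(OCOC)cc2OCOC)c(Br)c1[Li]
F9 | step 4 | 3-bromo-2-iodo-4-[2,4-bis(methoxymethoxy)phenyl]benzoic acid | OC(=O)c1ccc(-c2ccc(OCOC)cc2OCOC)c(Br)c1I
F0 | step 14 | none | none
A1 | alternative 1 | 3-(methoxymethoxy)-6H-benzo[c]chromen-6-one with a 1,1-diisopropyl-oxasilole ring fused across ring A C6 (Si) and C5 (CH2O) | COCOc1ccc2c(c1)OC(=O)c1c3c(ccc12)CO[Si]3(C(C)C)C(C)C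
A2 | alternative 1 | 2-ethynyl-5-(methoxymethoxy)phenyl 3-[diisopropyl(prop-2-yn-1-yloxy)silyl]prop-2-ynoate | C#Cc1ccc(OCOC)cc1OC(=O)C#C[Si](C(C)C)(C(C)C)OCC#C
A3 | alternative 2 | methyl 4-[2,4-bis(methoxymethoxy)phenyl]-3-[4-(methoxymethoxy)benzoyl]-2-{[4-(methoxymethoxy)phenyl]ethynyl}benzoate | COC(=O)c1ccc(-c2ccc(OCOC)cc2OCOC)c(C(=O)c2ccc(OCOC)cc2)c1C#Cc1ccc(OCOC)cc1
A4 | alternative 2 | methyl 3-[4-(methoxymethoxy)benzoyl]-4-{[4-(methoxymethoxy)phenyl]ethynyl}-2-oxo-2H-pyran-5-carboxylate | COC(=O)C1=COC(=O)C(C(=O)c2ccc(OCOC)cc2)=C1C#Cc1ccc(OCOC)cc1
A5 | alternative 2 | 1-ethynyl-2,4-bis(methoxymethoxy)benzene | C#Cc1ccc(OCOC)cc1OCOC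
A6 | alternative 3 | 7-bromo-8-{[(tert-butyldimethylsilyl)oxy]methyl}-3-(methoxymethoxy)-6H-benzo[c]chromen-6-one | COCOc1ccc2c(c1)OC(=O)c1c(Br)c(CO[Si](C)(C)C(C)(C)C)ccc12
A7 | alternative 3 | 3-(methoxymethoxy)phenyl 2-bromo-3-{[(tert-butyldimethylsilyl)oxy]methyl}-6-iodobenzoate | COCOc1cccc(OC(=O)c2c(I)ccc(CO[Si](C)(C)C(C)(C)C)c2Br)c1
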